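**Retrosynthetic overview**
1. Target 15 ⇐ 2-aryloxyphenol 13 by phenol-directed para/ortho dibromination of ring B (last step).
2. 13 ⇐ 2-aryloxy-4-nitrophenol 8 by deleting the nitro group (mesylate protection, reduction, diazotisation/H3PO2, demesylation).
3. Ring B of 8 is built de novo by a [3+3] double aldol condensation of aryloxyacetone 5 with sodium nitromalonaldehyde 6. The intermolecular aldol condensation joins the two fragments; the intramolecular aldol/dehydration closes and aromatises the ring.
4. 5 ⇐ 2,4-dibromo-6-methoxyphenol 3 + chloroacetone 4 (Williamson); 3 ⇐ guaiacol 1 by ortho- then para-bromination.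
5. Ring order: ring A comes ready-made from guaiacol and is brominated first; ring B is constructed on its oxygen and brominated last.

Assumption: the target has no stereocentre and no configurationally stable axis, so it is achiral and needs no stereocontrol.

**Route**

Step 1
Reactants: 1 guaiacol (2-methoxyphenol)
Product: 2 2-bromo-6-methoxyphenol
Conditions: tBuNH2 (2 equiv), Br2 (1.0 equiv), toluene, −30 °C; then 1 in CH2Cl2, −78 °C → rt
Reagents that add atoms: bromine, BrBr
Why: Amine-mediated ortho-selective electrophilic aromatic bromination, in which N-bromo-tert-butylamine delivers Br through the hydrogen-bonded phenol to the only free ortho position.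

Step 2
Reactants: 2 2-bromo-6-methoxyphenol
Product: 3 2,4-dibromo-6-methoxyphenol
Conditions: NBS (1.0 equiv), MeCN, 0 °C → rt
Reagents that add atoms: N-bromosuccinimide, O=C1CCC(=O)N1Br
Why: Electrophilic aromatic substitution para to the free OH, the strongest director; the site para to OMe is ortho to the existing Br and deactivated.

Step 3
Reactants: 3 2,4-dibromo-6-methoxyphenol; 4 chloroacetone
Product: 5 1-(2,4-dibromo-6-methoxyphenoxy)propan-2-one
Conditions: K2CO3 (1.5 equiv), DMF, 50 °C
Reagents that add atoms: none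
Why: Williamson ether synthesis, SN2 of the phenoxide on a highly reactive α-chloro ketone.

Step 4
Reactants: 5 1-(2,4-dibromo-6-methoxyphenoxy)propan-2-one; 6 sodium nitromalonaldehyde monohydrate (commercial; keep moist, the dry salt is impact-sensitive)
Product: 8 2-(2,4-dibromo-6-methoxyphenoxy)-4-nitrophenol, via open-chain aldol condensation enolate 7 (not isolated)
Conditions: 6 (1.2 equiv), NaOH (0.3 equiv), EtOH/H2O 1:1, rt, 3–5 d; then 2 M HCl to pH 2
Reagents that add atoms: none
Why: Nitromalonaldehyde benzannulation: an intermolecular aldol condensation of the ketone methyl group with one formyl group joins the fragments, then an intramolecular aldol condensation of the ArOCH2 carbon with the second formyl group closes the ring, and loss of two waters gives the nitrophenolate with regiochemistry fixed by connectivity.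

Step 5
Reactants: 8 2-(2,4-dibromo-6-methoxyphenoxy)-4-nitrophenol
Product: 9 2-(2,4-dibromo-6-methoxyphenoxy)-4-nitrophenyl methanesulfonate
Conditions: MsCl (1.2 equiv), Et3N (1.5 equiv), CH2Cl2, 0 °C → rt
Reagents that add atoms: methanesulfonyl chloride, CS(=O)(=O)Cl
Why: O-sulfonylation of an acidic phenol; it masks the OH so the later diazonium salt cannot collapse to a quinone diazide or azo-couple.

Step 6
Reactants: 9 2-(2,4-dibromo-6-methoxyphenoxy)-4-nitrophenyl methanesulfonate
Product: 10 4-amino-2-(2,4-dibromo-6-methoxyphenoxy)phenyl methanesulfonate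
Conditions: Fe powder (5 equiv), AcOH/EtOH/H2O, 70 °C
Reagents that add atoms: none
Why: Béchamp-type dissolving-metal nitro reduction, which leaves aryl bromides, the aryl mesylate and the ethers untouched.

Step 7
Reactants: 10 4-amino-2-(2,4-dibromo-6-methoxyphenoxy)phenyl methanesulfonate
Product: 12 2-(2,4-dibromo-6-methoxyphenoxy)phenyl methanesulfonate, via arenediazonium chloride 11 (not isolated)
Conditions: NaNO2 (1.1 equiv), 6 M HCl, THF/H2O, 0 °C; then 50% aq. H3PO2 (10 equiv), 0 °C → rt
Reagents that add atoms: none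
Why: Diazotisation followed by hypophosphorous acid hydrodediazoniation (radical chain), a standard deamination of a phenol-protected aniline; the aryl radical is not ortho to the ether, so no Pschorr cyclisation can occur.

Step 8
Reactants: 12 2-(2,4-dibromo-6-methoxyphenoxy)phenyl methanesulfonate
Product: 13 2-(2,4-dibromo-6-methoxyphenoxy)phenol
Conditions: KOH (4 equiv), MeOH/THF/H2O, 65 °C; then 1 M HCl
Reagents that add atoms: none
Why: Basic cleavage of the aryl mesylate at sulfur; unactivated aryl bromides and the aryl methyl ether are inert to hydroxide under these conditions.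

Step 9
Reactants: 13 2-(2,4-dibromo-6-methoxyphenoxy)phenol
Product: 15 2,4-dibromo-6-(2,4-dibromo-6-methoxyphenoxy)phenol, via para-monobromophenol 14 (not isolated)
Conditions: Br2 (2.1 equiv), AcOH, 15 °C → rt
Reagents that add atoms: bromine, BrBr
Why: Phenol-directed electrophilic aromatic bromination, first para then at the only free ortho position of the OH; ring A carries two bromines and no free OH and is far less reactive.

**Compound list**
1 | guaiacol (2-methoxyphenol) | COc1ccccc1O | starting material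
2 | 2-bromo-6-methoxyphenol | COc1cccc(Br)c1O | intermediate
3 | 2,4-dibromo-6-methoxyphenol | COc1cc(Br)cc(Br)c1O | intermediate
4 | chloroacetone | CC(=O)CCl | starting material
5 | 1-(2,4-dibromo-6-methoxyphenoxy)propan-2-one | CC(=O)COc1c(OC)cc(Br)cc1Br | intermediate
6 | sodium nitromalonaldehyde monohydrate | [Na+].[O-]C=C(C=O)[N+](=O)[O-].O | starting material
7 | sodium enolate of 6-(2,4-dibromo-6-methoxyphenoxy)-2-nitro-5-oxohex-3-enal (delocalised anion, C=C geometry not fixed) | [Na+].[O-]C=C(C=CC(=O)COc1c(OC)cc(Br)cc1Br)[N+](=O)[O-] | intermediate (not isolated)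
8 | 2-(2,4-dibromo-6-methoxyphenoxy)-4-nitrophenol | Oc1ccc(cc1Oc1c(OC)cc(Br)cc1Br)[N+](=O)[O-] | intermediate
9 | 2-(2,4-dibromo-6-methoxyphenoxy)-4-nitrophenyl methanesulfonate | CS(=O)(=O)Oc1ccc(cc1Oc1c(OC)cc(Br)cc1Br)[N+](=O)[O-] | intermediate
10 | 4-amino-2-(2,4-dibromo-6-methoxyphenoxy)phenyl methanesulfonate | CS(=O)(=O)Oc1ccc(N)cc1Oc1c(OC)cc(Br)cc1Br | intermediate
11 | 3-(2,4-dibromo-6-methoxyphenoxy)-4-(methylsulfonyloxy)benzenediazonium chloride | CS(=O)(=O)Oc1ccc(cc1Oc1c(OC)cc(Br)cc1Br)[N+]#N.[Cl-] | intermediate (not isolated)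
12 | 2-(2,4-dibromo-6-methoxyphenoxy)phenyl methanesulfonate | CS(=O)(=O)Oc1ccccc1Oc1c(OC)cc(Br)cc1Br | intermediate
13 | 2-(2,4-dibromo-6-methoxyphenoxy)phenol | Oc1ccccc1Oc1c(OC)cc(Br)cc1Br | intermediate
14 | 4-bromo-2-(2,4-dibromo-6-methoxyphenoxy)phenol | Oc1ccc(Br)cc1Oc1c(OC)cc(Br)cc1Br | intermediate (not isolated)
15 | 2,4-dibromo-6-(2,4-dibromo-6-methoxyphenoxy)phenol | COc1cc(Br)cc(Br)c1Oc1cc(Br)cc(Br)c1O | target

**Totals**
Total step count: 9. Longest linear sequence: 9 steps (1 → 15); 4 and 6 are bought.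

**Steps most likely to fail, with fallbacks**

Step 4 (aqueous double aldol benzannulation; lipophilic, unsymmetrical ketone). The fallback sets out from 3 and comes back at 15, building ring B by a Chan–Brownbridge [3+3] Mukaiyama-aldol cyclisation instead. Phenol 3 is O-alkylated with ethyl 4-chloroacetoacetate (NaH 2.2 equiv, THF, 0 °C → rt) to give ethyl 4-(2,4-dibromo-6-methoxyphenoxy)-3-oxobutanoate F1. Me3SiCl/Et3N (toluene, rt) gives ethyl 4-(2,4-dibromo-6-methoxyphenoxy)-3-(trimethylsilyloxy)but-2-enoate F2, and LDA then Me3SiCl (THF, −78 °C) gives 1-ethoxy-4-(2,4-dibromo-6-methoxyphenoxy)-1,3-bis(trimethylsilyloxy)buta-1,3-diene F3, used crude. TiCl4-mediated condensation of F3 with 1,1,3,3-tetramethoxypropane (CH2Cl2, −78 → 20 °C) gives ethyl 3-(2,4-dibromo-6-methoxyphenoxy)-2-hydroxybenzoate F4. Saponification (NaOH, MeOH/H2O, 60 °C, then HCl) gives 3-(2,4-dibromo-6-methoxyphenoxy)-2-hydroxybenzoic acid F5. Br2 (2.2 equiv) in aqueous AcOH brominates para to the OH to give 5-bromo-3-(2,4-dibromo-6-methoxyphenoxy)-2-hydroxybenzoic acid F6 (not isolated), which undergoes ipso-bromodecarboxylation at the carboxyl-bearing ortho carbon to give 15 directly.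

Step 1 (mono-ortho selectivity; 4-bromo and dibromo by-products). The fallback sets out from 1 and comes back at 2, replacing electrophilic substitution by directed ortho-metalation. Guaiacol 1 is protected with MOMCl/iPr2NEt (CH2Cl2, 0 °C → rt) as 1-methoxy-2-(methoxymethoxy)benzene F7. nBuLi (THF, 0 °C) lithiates ortho to the stronger directing OMOM group to give [3-methoxy-2-(methoxymethoxy)phenyl]lithium F8 (not isolated). Quenching with 1,2-dibromotetrachloroethane at −78 °C gives 1-bromo-3-methoxy-2-(methoxymethoxy)benzene F9, and HCl in MeOH (rt) removes the MOM group to return 2.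

Step 7 (diazonium reduction on a lipophilic substrate; incomplete reduction or tar). The fallback sets out from 10 and comes back at 14, using the amino group as the handle for the para bromine instead of deleting it. Amine 10 is diazotised with NaNO2 in 48% HBr/MeCN at 0 °C to give 3-(2,4-dibromo-6-methoxyphenoxy)-4-(methylsulfonyloxy)benzenediazonium bromide F10 (not isolated). Sandmeyer reaction with CuBr in HBr (60 °C) gives 4-bromo-2-(2,4-dibromo-6-methoxyphenoxy)phenyl methanesulfonate F11. KOH/MeOH as in step 8 then gives 14, here isolated, which needs only one equivalent of Br2 under the step 9 conditions to reach 15.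

**Further compounds**
F1 | step 4 | ethyl 4-(2,4-dibromo-6-methoxyphenoxy)-3-oxobutanoate | CCOC(=O)CC(=O)COc1c(OC)cc(Br)cc1Br
F2 | step 4 | ethyl 4-(2,4-dibromo-6-methoxyphenoxy)-3-(trimethylsilyloxy)but-2-enoate (E/Z mixture) | CCOC(=O)C=C(COc1c(OC)cc(Br)cc1Br)O[Si](C)(C)C
F3 | step 4 | 1-ethoxy-4-(2,4-dibromo-6-methoxyphenoxy)-1,3-bis(trimethylsilyloxy)buta-1,3-diene (isomer mixture) | CCOC(O[Si](C)(C)C)=CC(O[Si](C)(C)C)=COc1c(OC)cc(Br)cc1Br
F4 | step 4 | ethyl 3-(2,4-dibromo-6-methoxyphenoxy)-2-hydroxybenzoate | CCOC(=O)c1cccc(Oc2c(OC)cc(Br)cc2Br)c1O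
F5 | step 4 | 3-(2,4-dibromo-6-methoxyphenoxy)-2-hydroxybenzoic acid | OC(=O)c1cccc(Oc2c(OC)cc(Br)cc2Br)c1O
F6 | step 4 | 5-bromo-3-(2,4-dibromo-6-methoxyphenoxy)-2-hydroxybenzoic acid | OC(=O)c1cc(Br)cc(Oc2c(OC)cc(Br)cc2Br)c1O
F7 | step 1 | 1-methoxy-2-(methoxymethoxy)benzene | COCOc1ccccc1OC
F8 | step 1 | [3-methoxy-2-(methoxymethoxy)phenyl]lithium | [Li]c1cccc(OC)c1OCOC
F9 | step 1 | 1-bromo-3-methoxy-2-(methoxymethoxy)benzene | COCOc1c(Br)cccc1OC
F10 | step 7 | 3-(2,4-dibromo-6-methoxyphenoxy)-4-(methylsulfonyloxy)benzenediazonium bromide | CS(=O)(=O)Oc1ccc(cc1Oc1c(OC)cc(Br)cc1Br)[N+]#N.[Br-]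
F11 | step 7 | 4-bromo-2-(2,4-dibromo-6-methoxyphenoxy)phenyl methanesulfonate | CS(=O)(=O)Oc1ccc(Br)cc1Oc1c(OC)cc(Br)cc1Br
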